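- In the amber run, 39.2% of the charge stands in neither tetra adduct nor double product at 4.00 h, and we cannot see where it sits.

| flask | starting material | reagent | remark | time |
|---|---|---|---|---|
| amber | 0.010 M | 2.5 equiv | run made earlier |  |
| grey | 0.014 M | 2.5 equiv | run made earlier |  |
| violet | 0.022 M | 2.5 equiv | run made earlier |  |
| west | 0.010 M | 2.50 equiv | everything together at the start | 4.0 h |
| south-west | 0.010 M | 2.50 equiv (fed, over 2.5 h) | all else is in the flask from the start; the feed brings no volume worth counting | 4.0 h |
| north-west | 0.010 M | 2.50 equiv (fed, over 40 min) | all else is in the flask from the start; the feed brings no volume worth counting | 4.0 h |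
| north-east | 0.010 M | 2.50 equiv (in portions, 5, over 2.5 h) | first portion at the start, last at 2.5 h | 4.0 h |
| south-east | 0.010 M (fed, over 2.5 h) | 2.50 equiv | all else is in the flask from the start; the feed brings no volume worth counting | 4.0 h |

| run | time / h | tetra adduct / % | double product / % |
|---|---|---|---|
| amber | 0.333 | 8.4 | 19.1 |
| amber | 0.500 | 14.2 | 21.7 |
| amber | 0.667 | 19.7 | 22.6 |
| amber | 1.00 | 28.0 | 22.6 |
| amber | 1.50 | 34.7 | 22.1 |
| amber | 2.50 | 38.8 | 20.9 |
| amber | 4.00 | 40.2 | 20.6 |
| grey | 0.417 | 17.6 | 22.7 |
| grey | 0.667 | 26.8 | 23.1 |
| grey | 0.833 | 30.9 | 22.4 |
| grey | 1.33 | 36.3 | 21.5 |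
| grey | 2.00 | 39.3 | 21.0 |
| grey | 3.00 | 40.1 | 21.0 |
| grey | 5.00 | 40.3 | 21.0 |
| violet | 0.667 | 33.9 | 22.0 |
| violet | 1.33 | 39.2 | 21.5 |
| violet | 2.00 | 40.1 | 21.0 |
| violet | 3.00 | 39.8 | 20.7 |
| violet | 4.00 | 39.9 | 21.0 |
| violet | 5.00 | 39.9 | 21.3 |

(readings scatter by 0.3 percentage points)

- a reading or a percentage of tetra adduct counts all its forms, free or not

* the flask with the highest share of tetra adduct in tetra adduct plus double product ("all alike" if they lie within 1.5 percentage points) (west / south-west / north-west / north-east / south-east / all alike)
* share of tetra adduct in tetra adduct plus double product at the end, west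
* share of tetra adduct in tetra adduct plus double product at the end, south-west
* share of tetra adduct in tetra adduct plus double product at the end, north-west
* share of tetra adduct in tetra adduct plus double product at the end, north-east
* share of tetra adduct in tetra adduct plus double product at the end, south-east

- What we can read is the share of tetra adduct in the two, the selectivity of the run: amber ends at 66.1%, and violet, at twice the concentration, ends at 65.2%.
- Amber reads 19.7% tetra adduct at 0.667 h, half of its last reading, and we call that time the clock.
- The clock shortens as concentration rises: violet reads 33.9% at 0.667 h and amber 34.7% at 1.50 h, a time ratio of 2.25 against a concentration ratio of 2.20.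
- The feed number is the feed time divided by the clock at the flask's concentration 3.75.
- South-east starts with its reagent in the flask and receives starting material by feed, at feed number 3.75.
- Leave that feed at its rate: 2.5 h is longer than the clock, so the early portions meet the reagent charge and have time to go far along, while the late portions find less reagent.
- We expect south-east above 66.1%, and we hold the other flasks near it, since amber and violet end only 0.92 percentage points apart.
- The forecast names south-east, with 71.5% (68% to 76%), and gives west 66%, south-west 65%, north-west 65.7% and north-east 65.2%. Its ground for south-east is that feeding starting material into excess reagent keeps starting material low against double product, which favours tetra adduct; of the reagent feeds it says “dosing reagent changes nothing except slight incompleteness at 4 h”.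
- South-east gives 77.1%, which is 5.6 points above the forecast; west gives 65.5%, south-west 64.1%, north-west 65.4% and north-east 63.7%. South-east holds 13.3% double product at 4.00 h, against 21.1% in west. At feed number 3.75, the south-east share stands 11 points above the amber share.

    starting material + reagent → first product + by-product (k = 9.36 L mol⁻¹ min⁻¹)
    reagent + first product → double product + by-product (k = 3.12 L mol⁻¹ min⁻¹)
    reagent + double product → triple product + by-product (k = 6.04 L mol⁻¹ min⁻¹)
    reagent + triple product → tetra adduct + by-product (k = 27.4 L mol⁻¹ min⁻¹)
    reagent ⇌ dormant form (K = 0.560, k = 0.182 min⁻¹)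
    crystals ⇌ tetra adduct, rate k6*(cs6 - [tetra adduct]) while solid is left; crystals form when [tetra adduct] > cs6 (solubility = 1.50 mM, k = 5.34 min⁻¹)

- The neighbour is south-east at 0.017 M starting material, equivalents held. Its feed number is 6.37, higher than 3.75, so we expect a share above 77.1%; it gives 82.2%.

(The earlier runs and the new flask stem from a simulated flask on assumed constants, and the scatter is random.)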